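Germacranolide numbering is used (lactone carbonyl C12, its α-carbon C11, β-carbon C7, lactone oxygen on C6). The route rests on making the C11–C12 bond of the butenolide ring by ring contraction. The oxygen atoms on C6 and C3 flank the Z-olefin C4=C5, so they are first tied into a seven-membered cyclic carbonate by tethered ring-closing metathesis, which also fixes the Z geometry. The precursor carries a Z-iodoalkene at C11; iodine–magnesium exchange makes C11 attack the carbonate carbon, the seven-membered ring contracts to the five-membered butenolide, and the released O3 alkoxide is acetylated. B-alkyl Suzuki macrocyclisation and a singlet-oxygen ene reaction complete the target.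

Key step: step 8

Numbering in the Why lines: C1–C10 ring carbons, C11–C13 lactone carbons, C14 on C10, C15 on C4.
Assumption: the sense of induction of (S)-TRIP (step 1) and of (S,S)-ProPhenol (step 4) is taken from the accepted transition-state models; if either is opposite, the antipodal catalyst is used and nothing else changes.

Step 1
Reactants: 1 methacrolein; 2 allenylboronic acid pinacol ester
Product: 4 (3S)-2-methylhex-1-en-5-yn-3-ol, via homopropargylic pinacol borate 3 (not isolated)
Conditions: (S)-TRIP phosphoric acid (5 mol%), 4 Å MS, toluene, 0 °C; aqueous work-up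
Reagents that add atoms: none
Why: Chiral-phosphoric-acid-catalysed propargylboration, in which the allenylboronate reacts through a closed six-membered SE2' transition state held by the acid, so that one aldehyde face is selected and C3 should be set as S.

Step 2
Reactants: 4 (3S)-2-methylhex-1-en-5-yn-3-ol
Product: 6 (3S)-2-methylhept-1-en-5-yn-3-ol, via dilithium alkoxide acetylide 5 (not isolated)
Conditions: n-BuLi (2.1 equiv), THF, −78 °C; MeI, −78 °C → rt
Reagents that add atoms: iodomethane, CI
Why: Acetylide alkylation of the dianion, whose acetylide carbon is far more nucleophilic than the lithium alkoxide in THF, so only the alkyne terminus should be methylated and C3 is untouched.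

Step 3
Reactants: 6 (3S)-2-methylhept-1-en-5-yn-3-ol
Product: 8 (3S,5E)-6-bromo-2-methylhepta-1,5-dien-3-ol, via alkenylzirconocene 7 (not isolated)
Conditions: Cp2Zr(H)Cl (2.5 equiv), THF, rt → 40 °C; NBS, 0 °C
Reagents that add atoms: N-bromosuccinimide, O=C1CCC(=O)N1Br
Why: Syn-hydrozirconation of the internal alkyne should place zirconium on the less hindered methyl-bearing carbon after equilibration with excess reagent, and bromodezirconation with retention then gives the E-2-bromoalkene (future C1=C10 with C14 cis to C2), the 1,1-disubstituted olefin reacting far more slowly.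

Step 4
Reactants: 9 acrolein; 10 tert-butyldimethyl(prop-2-yn-1-yloxy)silane
Product: 12 (4R)-1-[(tert-butyldimethylsilyl)oxy]hex-5-en-2-yn-4-ol, via methylzinc alkoxide 11 (not isolated)
Conditions: (S,S)-ProPhenol (10 mol%), Me2Zn (3 equiv), Ph3PO (20 mol%), toluene, 0 °C
Reagents that add atoms: none
Why: Dinuclear zinc–ProPhenol asymmetric alkynylation, in which the alkynylzinc made from Me2Zn is delivered 1,2 to one face of the enal carbonyl inside the chiral bimetallic pocket, which should set C6 as R.

Step 5
Reactants: 12 (4R)-1-[(tert-butyldimethylsilyl)oxy]hex-5-en-2-yn-4-ol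
Product: 14 (2Z,4R)-1-[(tert-butyldimethylsilyl)oxy]-3-ethenyl-2-iodohexa-2,5-dien-4-ol, via cyclic alkenylmagnesium alkoxide 13 (not isolated)
Conditions: CH2=CHMgCl (4 equiv), THF–cyclohexane, reflux; I2, THF, −78 → 0 °C
Reagents that add atoms: vinylmagnesium chloride, C=C[Mg]Cl; iodine, II
Why: Alkoxide-directed anti-carbomagnesiation of the propargylic alcohol delivers vinyl to the proximal alkyne carbon C7 and leaves magnesium on C11 in a five-membered chelate, so iodinolysis with retention should give the tetrasubstituted iodoalkene with iodine cis to C6.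

Step 6
Reactants: 8 (3S,5E)-6-bromo-2-methylhepta-1,5-dien-3-ol; 14 (2Z,4R)-1-[(tert-butyldimethylsilyl)oxy]-3-ethenyl-2-iodohexa-2,5-dien-4-ol
Product: 16 mixed carbonate of 8 (through O3) and 14 (through O6), via imidazole-1-carboxylate 15 (not isolated)
Conditions: 8, CDI, CH2Cl2, rt; then 14, DBU, MeCN, 40 °C
Reagents that add atoms: 1,1'-carbonyldiimidazole, O=C(n1ccnc1)n1ccnc1
Why: Stepwise carbonate synthesis, in which the imidazole carboxylate of the less hindered alcohol acylates the second alcohol under DBU activation, so that only the mixed carbonate should form and neither carbinol centre is touched.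

Step 7
Reactants: 16 mixed carbonate
Product: 17 seven-membered cyclic carbonate (4,7-dihydro-1,3-dioxepin-2-one with Z-C4=C5, C3 S, C6 R)
Conditions: second-generation Grubbs catalyst RuCl2(=CHPh)(H2IMes)(PCy3) (10 mol%), toluene (2 mM), 80 °C
Reagents that add atoms: none
Why: Tethered ring-closing metathesis, in which the C6 vinyl and C3 isopropenyl groups close the seven-membered ring most readily (vinyl/vinyl would need a cyclobutene, diene-vinyl/isopropenyl an eight-membered ring), the ring forces the new trisubstituted C4=C5 bond to be Z, and only ethene is released.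

Step 8
Reactants: 17 seven-membered cyclic carbonate
Product: 20 (5R)-5-[(1Z,3S,5E)-3-acetoxy-6-bromo-2-methylhepta-1,5-dien-1-yl]-3-[(tert-butyldimethylsilyloxy)methyl]-4-ethenylfuran-2(5H)-one, via alkenylmagnesium chloride 18 (not isolated), via chloromagnesium alkoxide 19 (not isolated)
Conditions: i-PrMgCl·LiCl (1.1 equiv), THF, −40 → 0 °C; then Ac2O, DMAP, 0 °C → rt
Reagents that add atoms: acetic anhydride, CC(=O)OC(C)=O
Why: Iodine–magnesium exchange occurs at the tetrasubstituted alkenyl iodide (the alkenyl bromide exchanges much more slowly), and the alkenylmagnesium, held cis to C6, adds to the carbonate carbonyl in a 5-exo-trig acyl substitution that forms C11–C12. The bicyclic tetrahedral alkoxide should collapse by loss of the O3 alkoxide, because this keeps the conjugated five-membered lactone and opens the seven-membered ring, so the carbonate ring contracts to the butenolide. The closest known reaction type is the Parham cyclisation, that is halogen–metal exchange followed by intramolecular acylation of the carbanion by a carbonate or carbamate to give a lactone. No stereocentre is created, and C3 and C6 keep their configuration because only the C12–O3 bond is broken. The step needs exchange and cyclisation to outrun addition of i-PrMgCl to the carbonate and β-elimination of the silyloxy group, which low temperature, one equivalent of reagent and the proximity of C11 to C12 should secure. The freed C3 magnesium alkoxide is acetylated in the same flask, which differentiates O3 from O6 without protecting groups.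

Step 9
Reactants: 20 butenolide acetate
Product: 22 (3S,6R)-3-acetoxy-13-[(tert-butyldimethylsilyl)oxy]germacra-1(10)E,4Z,7(11)-trien-12,6-olide, via B-alkyl-9-BBN adduct 21 (not isolated)
Conditions: 9-BBN-H, THF, 0 °C → rt; then Pd(dppf)Cl2 (15 mol%), AsPh3, aq K3PO4, THF/DMF, rt, slow addition (2 mM)
Reagents that add atoms: none
Why: 9-BBN should hydroborate the only monosubstituted olefin at its terminus (C9), and intramolecular B-alkyl Suzuki–Miyaura coupling with the alkenyl bromide under high dilution closes the ten-membered ring at C9–C10 with retention of the E geometry of C1=C10.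

Step 10
Reactants: 22 silyl ether macrocycle
Product: 23 (3S,6R)-3-acetoxy-13-hydroxygermacra-1(10)E,4Z,7(11)-trien-12,6-olide
Conditions: HF·pyridine, pyridine, THF, 0 °C → rt
Reagents that add atoms: none
Why: Buffered fluoride cleavage of the primary silyl ether should leave the acetate, the lactone and the acid-sensitive 1,5-diene intact.

Step 11
Reactants: 23 hydroxy macrocycle
Product: 24 (3S,6R)-3,13-diacetoxygermacra-1(10)E,4Z,7(11)-trien-12,6-olide
Conditions: Ac2O, pyridine, DMAP (cat.), CH2Cl2, 0 °C
Reagents that add atoms: acetic anhydride, CC(=O)OC(C)=O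
Why: DMAP-catalysed acetylation of the primary allylic alcohol under mild base that should not epimerise C6.

Step 12
Reactants: 24 diacetate
Product: 25 (1R,3S,6R)-3,13-diacetoxy-1-hydroperoxygermacra-4Z,7(11),10(14)-trien-12,6-olide (target)
Conditions: O2, hν (visible), tetraphenylporphyrin (cat.), CH2Cl2, −20 °C
Reagents that add atoms: dioxygen, O=O
Why: Schenck ene reaction, in which singlet oxygen should attack only the electron-rich C1=C10 bond (C4=C5 is deactivated by two allylic acyloxy groups, C7=C11 by conjugation), take hydrogen from the C14 methyl on the disubstituted side of the E-olefin (cis effect) so that oxygen binds C1 and the double bond moves to C10=C14, and approach the exposed outer face of the olefin, which is expected to give the 1R hydroperoxide syn to the C3 acetate.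

Compound list
1 | methacrolein | C=C(C)C=O | starting material
2 | allenylboronic acid pinacol ester | C=C=CB1OC(C)(C)C(C)(C)O1 | starting material
3 | (3S)-2-methylhex-1-en-5-yn-3-yl pinacol borate (not isolated) | C=C(C)[C@H](CC#C)OB1OC(C)(C)C(C)(C)O1 | intermediate
4 | (3S)-2-methylhex-1-en-5-yn-3-ol | C=C(C)[C@@H](O)CC#C | intermediate
5 | dilithium alkoxide acetylide of 4 (not isolated) | C=C(C)[C@@H](O[Li])CC#C[Li] | intermediate
6 | (3S)-2-methylhept-1-en-5-yn-3-ol | C=C(C)[C@@H](O)CC#CC | intermediate
7 | (E)-alkenylzirconocene chloride of 6 with zirconium on the methyl-bearing carbon and on oxygen (not isolated) | C=C(C)[C@@H](O[Zr](Cl)(C1C=CC=C1)C1C=CC=C1)C/C=C(\C)[Zr](Cl)(C1C=CC=C1)C1C=CC=C1 | intermediate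
8 | (3S,5E)-6-bromo-2-methylhepta-1,5-dien-3-ol | C=C(C)[C@@H](O)C/C=C(\C)Br | intermediate
9 | acrolein | C=CC=O | starting material
10 | tert-butyldimethyl(prop-2-yn-1-yloxy)silane | C#CCO[Si](C)(C)C(C)(C)C | starting material
11 | methylzinc alkoxide of 12 (not isolated) | C=C[C@@H](O[Zn]C)C#CCO[Si](C)(C)C(C)(C)C | intermediate
12 | (4R)-1-[(tert-butyldimethylsilyl)oxy]hex-5-en-2-yn-4-ol | C=C[C@@H](O)C#CCO[Si](C)(C)C(C)(C)C | intermediate
13 | cyclic alkenylmagnesium alkoxide (1-oxa-2-magnesacyclopent-3-ene with Mg on C11 and O6; not isolated) | C=C[C@H]1O[Mg]C(CO[Si](C)(C)C(C)(C)C)=C1C=C | intermediate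
14 | (2Z,4R)-1-[(tert-butyldimethylsilyl)oxy]-3-ethenyl-2-iodohexa-2,5-dien-4-ol | C=C[C@@H](O)/C(C=C)=C(\I)CO[Si](C)(C)C(C)(C)C | intermediate
15 | (3S,5E)-6-bromo-2-methylhepta-1,5-dien-3-yl imidazole-1-carboxylate (not isolated) | C=C(C)[C@H](C/C=C(\C)Br)OC(=O)n1ccnc1 | intermediate
16 | mixed carbonate of 8 and 14 | C=C(C)[C@H](C/C=C(\C)Br)OC(=O)O[C@H](C=C)/C(C=C)=C(\I)CO[Si](C)(C)C(C)(C)C | intermediate
17 | seven-membered cyclic carbonate: 4-[(E)-3-bromobut-2-enyl]-5-methyl-7-[(Z)-iododienyl]-4,7-dihydro-1,3-dioxepin-2-one (C3 S, C6 R) | O=C1O[C@@H](C/C=C(\C)Br)/C(C)=C\[C@@H](O1)/C(C=C)=C(\I)CO[Si](C)(C)C(C)(C)C | intermediate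
18 | alkenylmagnesium chloride from 17 (Mg on C11; not isolated) | O=C1O[C@@H](C/C=C(\C)Br)/C(C)=C\[C@@H](O1)/C(C=C)=C(\[Mg]Cl)CO[Si](C)(C)C(C)(C)C | intermediate
19 | butenolide C3 chloromagnesium alkoxide (not isolated) | O=C1O[C@H](/C=C(/C)[C@@H](O[Mg]Cl)C/C=C(\C)Br)C(C=C)=C1CO[Si](C)(C)C(C)(C)C | intermediate
20 | (5R)-5-[(1Z,3S,5E)-3-acetoxy-6-bromo-2-methylhepta-1,5-dien-1-yl]-3-[(tert-butyldimethylsilyloxy)methyl]-4-ethenylfuran-2(5H)-one | O=C1O[C@H](/C=C(/C)[C@@H](OC(C)=O)C/C=C(\C)Br)C(C=C)=C1CO[Si](C)(C)C(C)(C)C | intermediate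
21 | B-alkyl-9-BBN adduct of 20 (boron on C9; not isolated) | O=C1O[C@H](/C=C(/C)[C@@H](OC(C)=O)C/C=C(\C)Br)C(CCB2C3CCCC2CCC3)=C1CO[Si](C)(C)C(C)(C)C | intermediate
22 | (3S,6R)-3-acetoxy-13-[(tert-butyldimethylsilyl)oxy]germacra-1(10)E,4Z,7(11)-trien-12,6-olide | C/C1=C\C[C@H](OC(C)=O)/C(C)=C\[C@H]2OC(=O)C(CO[Si](C)(C)C(C)(C)C)=C2CC1 | intermediate
23 | (3S,6R)-3-acetoxy-13-hydroxygermacra-1(10)E,4Z,7(11)-trien-12,6-olide | C/C1=C\C[C@H](OC(C)=O)/C(C)=C\[C@H]2OC(=O)C(CO)=C2CC1 | intermediate
24 | (3S,6R)-3,13-diacetoxygermacra-1(10)E,4Z,7(11)-trien-12,6-olide | C/C1=C\C[C@H](OC(C)=O)/C(C)=C\[C@H]2OC(=O)C(COC(C)=O)=C2CC1 | intermediate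
25 | (1R,3S,6R)-3,13-diacetoxy-1-hydroperoxygermacra-4Z,7(11),10(14)-trien-12,6-olide (CNP0174966.1) | C=C1CCC2=C(COC(C)=O)C(=O)O[C@@H]2/C=C(/C)[C@@H](OC(C)=O)C[C@H]1OO | target

Total step count: 12. Longest linear sequence: 10 steps (steps 1–3, then 6–12).

Steps most likely to fail

Step 9 (macrocyclisation). What may go wrong: the alkylborane may be lost by protodeboronation or intermolecular coupling before the slow ten-membered ring closure, and C6 may epimerise in the basic medium. The fallback sets out from 20 and returns at 22. Hydroboration of 20 with 9-BBN and oxidation with NaBO3·4H2O should give the primary C9 alcohol F3. An Appel reaction (I2, PPh3, imidazole) should convert it into the primary C9 iodide F4. A nickel-catalysed reductive cross-electrophile coupling of the alkyl iodide with the alkenyl bromide (NiBr2(dme), 4,4'-di-tert-butyl-2,2'-bipyridine, Mn powder, DMA, high dilution) would then close C9–C10 to 22 without base and without an organoboron intermediate.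

Step 12 (ene reaction). What may go wrong: singlet oxygen may attack the wrong face of the C1=C10 olefin, or both faces. The fallback sets out from 24 and returns at 25. Photooxygenation as in step 12, with reduction of the crude hydroperoxides by PPh3 in the same flask, should give the C1 allylic alcohol F5 in either configuration. Dess–Martin oxidation converges both epimers on the exocyclic enone F6. Corey–Bakshi–Shibata reduction ((R)-2-methyl-oxazaborolidine, catecholborane, −78 °C) should give the 1S alcohol F7 under reagent control. Mesylation (MsCl, Et3N, −78 °C) gives the mesylate F8, and displacement with anhydrous H2O2 in Et2O at low temperature, with inversion, should give the 1R hydroperoxide 25.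

Step 8 (key step). What may go wrong: the exchange reagent may add to the strained carbonate, or the alkenylmagnesium may lose the β-silyloxy group to form an allene, before cyclisation. The fallback sets out from 17 and returns at 20. Methanolysis of the carbonate (K2CO3, MeOH, 0 °C) should give the iodo diol F1. Palladium-catalysed carbonylative lactonisation (Pd(PPh3)4, CO 1 atm, K2CO3, THF, 50 °C) should insert CO into the C11–I bond only, the alkenyl bromide being slower, and the C6 hydroxyl closes the five-membered ring to the C3-hydroxy butenolide F2. Acetylation of the remaining C3 hydroxyl (Ac2O, pyridine) returns 20.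

Further compounds
F1 | step 8 | iodo diol from methanolysis of 17 (C3 S, C6 R, Z-C4=C5) | O[C@@H](C/C=C(\C)Br)/C(C)=C\[C@@H](O)/C(C=C)=C(\I)CO[Si](C)(C)C(C)(C)C
F2 | step 8 | C3-hydroxy butenolide (deacetyl 20) | O=C1O[C@H](/C=C(/C)[C@@H](O)C/C=C(\C)Br)C(C=C)=C1CO[Si](C)(C)C(C)(C)C
F3 | step 9 | primary C9 alcohol from hydroboration–oxidation of 20 | O=C1O[C@H](/C=C(/C)[C@@H](OC(C)=O)C/C=C(\C)Br)C(CCO)=C1CO[Si](C)(C)C(C)(C)C
F4 | step 9 | primary C9 iodide | O=C1O[C@H](/C=C(/C)[C@@H](OC(C)=O)C/C=C(\C)Br)C(CCI)=C1CO[Si](C)(C)C(C)(C)C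
F5 | step 12 | 3,13-diacetoxy-1-hydroxygermacra-4Z,7(11),10(14)-trien-12,6-olide (either configuration at C1) | C=C1CCC2=C(COC(C)=O)C(=O)O[C@@H]2/C=C(/C)[C@@H](OC(C)=O)CC1O
F6 | step 12 | 3,13-diacetoxy-1-oxogermacra-4Z,7(11),10(14)-trien-12,6-olide | C=C1CCC2=C(COC(C)=O)C(=O)O[C@@H]2/C=C(/C)[C@@H](OC(C)=O)CC1=O
F7 | step 12 | (1S)-3,13-diacetoxy-1-hydroxygermacra-4Z,7(11),10(14)-trien-12,6-olide | C=C1CCC2=C(COC(C)=O)C(=O)O[C@@H]2/C=C(/C)[C@@H](OC(C)=O)C[C@@H]1O
F8 | step 12 | (1S)-1-methanesulfonate of F7 | C=C1CCC2=C(COC(C)=O)C(=O)O[C@@H]2/C=C(/C)[C@@H](OC(C)=O)C[C@@H]1OS(C)(=O)=O
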